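Cuts: the C7 O–methyl bond and two O–benzyl bonds on unit B (protecting groups). Next, C3–C4 and O1–C2 of the unit A pyranone, which gives a salicylaldehyde and a unit B coumarin-3-acetic acid whose CH2 carbon is C3, so C3–C3' comes from succinic anhydride. Last, C4a–C8a of the unit A benzene ring.
Enabling feature: in the benzene ring of unit A, C6, C7, C8 and C8a are adjacent and each bears oxygen, matching the four ring carbons of dimethyl squarate. C5 (H) and C4a (bearing C4) correspond to an alkene carrying a masked aldehyde.
Forward order: squarate plus an acrolein-acetal vinyllithium gives the cyclobutenone, which expands to the unit A benzene ring. In parallel, the unit B pyranone is built. The unit A pyranone closes when the two fragments are joined, followed by debenzylation and C7 demethylation.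
Stereochemistry: the target has no stereocentre. The racemic quaternary carbon of the cyclobutenone and the sp3 carbon of the dienone both vanish on aromatisation, and the alkene geometry is erased as well.

Key step: step 3

Remark: unprimed locants refer to unit A (the 7-hydroxy-6,8-dimethoxycoumarin) and primed locants to unit B (the 6,7-dihydroxycoumarin). Rotation about C3–C3' is assumed to be free, so the target is treated as achiral.

Step 1
Reactants: 1 3,3-diethoxyprop-1-yne
Product: 2 (E)-tributyl(3,3-diethoxyprop-1-enyl)stannane
Conditions: Bu3SnH, AIBN (cat.), neat, 85 °C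
Reagents that add atoms: tributyltin hydride, CCCC[SnH](CCCC)CCCC
Why: Radical hydrostannylation, in which the stannyl radical adds to the terminal alkyne carbon and reversible addition–elimination of tin radicals at this temperature moves the vinylstannane to the more stable E isomer; any remaining Z isomer would lead to the same arene in step 3.

Step 2
Reactants: 2 (E)-tributyl(3,3-diethoxyprop-1-enyl)stannane; 3 dimethyl squarate
Product: 6 rac-4-[(E)-3,3-diethoxyprop-1-enyl]-2,3,4-trimethoxycyclobut-2-en-1-one, via vinyllithium 4 (not isolated), via lithium alkoxide 5 (not isolated)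
Conditions: n-BuLi, THF, −78 °C; cannulate into 3, THF, −78 °C; MeOTf, −78 to 0 °C; aq. NaHCO3
Reagents that add atoms: methyl triflate, COS(=O)(=O)C(F)(F)F; n-butyllithium, [Li]CCCC (supplies only the lithium of 4 and 5)
Why: Tin–lithium exchange with retention of geometry, 1,2-addition of the vinyllithium to one of the two equivalent squarate carbonyls and O-methylation of the tertiary alkoxide by MeOTf form the standard sequence to 4-alkenyl-4-alkoxycyclobutenones; the quaternary carbon is formed racemic and disappears in step 3.

Step 3
Reactants: 6 rac-4-[(E)-3,3-diethoxyprop-1-enyl]-2,3,4-trimethoxycyclobut-2-en-1-one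
Product: 9 6-(diethoxymethyl)-2,3,4-trimethoxyphenol, via dienylketene 7 (not isolated), via cyclohexadienone 8 (not isolated)
Conditions: degassed toluene (0.02 M), base-washed glassware, 110 °C
Reagents that add atoms: none
Why: Heat breaks the C1–C4 bond of the cyclobutenone in a four-electron conrotatory opening to dienylketene 7, and the donor methoxy on the sp3 carbon turns outward, so the alkenyl arm turns inward and ends up cis to the ketene. A six-electron disrotatory electrocyclisation then joins the ketene carbon (future C8a) to the far alkene carbon (future C4a), closing the six-membered carbocycle as dienone 8, and enolisation to phenol 9 makes the sequence irreversible. This is the Moore-type thermal ring expansion of squarate-derived 4-alkenyl-4-alkoxycyclobutenones, a known route to highly oxygenated phenols and hydroquinone monoethers. No stereocentre remains, because the quaternary carbon of 6 becomes sp2 in 7 and the single sp3 ring carbon of 8 is lost on tautomerisation. The step needs torquoselective opening, which the C4 methoxy group provides, and one fixed substituent order, which the symmetry of dimethyl squarate provides by allowing only one 1,2-adduct, so OH, OMe, OMe, OMe, H and CH(OEt)2 must follow one another around the ring. The E alkene keeps the acetal on the outside of the closing triene, and dilute, acid-free, oxygen-free solution protects the ketene and the acetal.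

Step 4
Reactants: 9 6-(diethoxymethyl)-2,3,4-trimethoxyphenol
Product: 10 2-hydroxy-3,4,5-trimethoxybenzaldehyde
Conditions: 1 M HCl, THF, rt
Reagents that add atoms: water, O
Why: Acid-catalysed acetal hydrolysis, made easy by the ortho hydroxyl and para methoxy donors that stabilise the benzylic oxocarbenium ion, while aryl methyl ethers are inert to dilute acid.

Step 5
Reactants: 11 2,4,5-trihydroxybenzaldehyde
Product: 12 4,5-bis(benzyloxy)-2-hydroxybenzaldehyde
Conditions: BnBr (2.05 equiv), K2CO3 (2.1 equiv), DMF, N2, rt
Reagents that add atoms: benzyl bromide, BrCc1ccccc1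
Why: Williamson etherification in which the 2-OH, hydrogen-bonded to the formyl oxygen, reacts last, the same selectivity known for the 4-OH of 2,4-dihydroxybenzaldehyde and the 5-OH of 2,5-dihydroxybenzaldehyde.

Step 6
Reactants: 12 4,5-bis(benzyloxy)-2-hydroxybenzaldehyde; 13 succinic anhydride
Product: 15 2-[6,7-bis(benzyloxy)-2-oxo-2H-chromen-3-yl]acetic acid, via aryl hemisuccinate 14 (not isolated)
Conditions: 13 (3 equiv), anhydrous disodium succinate, melt, N2, 160 °C; aq. NaHCO3, then HCl
Reagents that add atoms: none
Why: Perkin condensation with succinic anhydride, the classical entry to coumarin-3-acetic acids, in which the phenol is acylated to 14, the CH2 next to the aryl ester carbonyl undergoes aldol condensation with the neighbouring aldehyde to close the six-membered lactone ring, and excess anhydride suppresses a second condensation.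

Step 7
Reactants: 10 2-hydroxy-3,4,5-trimethoxybenzaldehyde; 15 2-[6,7-bis(benzyloxy)-2-oxo-2H-chromen-3-yl]acetic acid
Product: 17 6',7'-bis(benzyloxy)-6,7,8-trimethoxy-3,3'-bicoumarin, via aryl ester 16 (not isolated)
Conditions: Ac2O, Et3N, 120 °C
Reagents that add atoms: none
Why: Perkin–Oglialoro condensation as used for 3-arylcoumarins and 3,3'-bicoumarins, in which Ac2O activates the acid, the phenol of 10 is acylated to 16, and its CH2 (flanked by the ester carbonyl and the C3'=C4' bond) is deprotonated by Et3N and condenses with the ortho aldehyde, forming C3=C4 and closing the unit A pyranone with C3–C3' already in place.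

Step 8
Reactants: 17 6',7'-bis(benzyloxy)-6,7,8-trimethoxy-3,3'-bicoumarin
Product: 18 6',7'-dihydroxy-6,7,8-trimethoxy-3,3'-bicoumarin
Conditions: H2 (1 atm), 10% Pd/C, THF–MeOH, rt
Reagents that add atoms: none
Why: Hydrogenolysis of aryl benzyl ethers over Pd/C, under which the trisubstituted conjugated C3=C4 bonds of 3-substituted coumarins and the aryl methyl ethers normally survive.

Step 9
Reactants: 18 6',7'-dihydroxy-6,7,8-trimethoxy-3,3'-bicoumarin
Product: 19 arteminorin C (6',7,7'-trihydroxy-6,8-dimethoxy-3,3'-bicoumarin)
Conditions: LiCl (excess), DMF, argon, 150 °C; then 1 M HCl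
Reagents that add atoms: none
Why: SN2 dealkylation of an acceptor-activated aryl methyl ether by chloride (the LiCl/DMF method), with the site preference seen when 3,4,5-trimethoxybenzaldehyde is converted into syringaldehyde: only the C7 oxygen is para to C4a and conjugated with the lactone carbonyl, so only it leaves as a stabilised phenoxide, its methyl group is twisted out of plane by two ortho methoxy groups, and the resulting phenoxide deactivates the ring toward further cleavage at C6 and C8.

Compound list
1 | 3,3-diethoxyprop-1-yne | C#CC(OCC)OCC | starting material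
2 | (E)-tributyl(3,3-diethoxyprop-1-enyl)stannane | CCCC[Sn](CCCC)(CCCC)/C=C/C(OCC)OCC | intermediate
3 | dimethyl squarate | COC1=C(OC)C(=O)C1=O | starting material
4 | [(E)-3,3-diethoxyprop-1-enyl]lithium | [Li]/C=C/C(OCC)OCC | intermediate
5 | lithium 1-[(E)-3,3-diethoxyprop-1-enyl]-2,3-dimethoxy-4-oxocyclobut-2-en-1-olate (racemic) | COC1=C(OC)C([O-])(/C=C/C(OCC)OCC)C1=O.[Li+] | intermediate
6 | rac-4-[(E)-3,3-diethoxyprop-1-enyl]-2,3,4-trimethoxycyclobut-2-en-1-one | COC1=C(OC)C(OC)(/C=C/C(OCC)OCC)C1=O | intermediate
7 | (3Z,5E)-7,7-diethoxy-2,3,4-trimethoxyhepta-1,3,5-trien-1-one | O=C=C(OC)/C(OC)=C(OC)\C=C\C(OCC)OCC | intermediate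
8 | rac-6-(diethoxymethyl)-2,3,4-trimethoxycyclohexa-2,4-dien-1-one | O=C1C(OC)=C(OC)C(OC)=CC1C(OCC)OCC | intermediate
9 | 6-(diethoxymethyl)-2,3,4-trimethoxyphenol | COc1cc(C(OCC)OCC)c(O)c(OC)c1OC | intermediate
10 | 2-hydroxy-3,4,5-trimethoxybenzaldehyde | COc1cc(C=O)c(O)c(OC)c1OC | intermediate
11 | 2,4,5-trihydroxybenzaldehyde | O=Cc1cc(O)c(O)cc1O | starting material
12 | 4,5-bis(benzyloxy)-2-hydroxybenzaldehyde | O=Cc1cc(OCc2ccccc2)c(OCc2ccccc2)cc1O | intermediate
13 | succinic anhydride | O=C1CCC(=O)O1 | starting material
14 | 4-[4,5-bis(benzyloxy)-2-formylphenoxy]-4-oxobutanoic acid | O=Cc1cc(OCc2ccccc2)c(OCc2ccccc2)cc1OC(=O)CCC(=O)O | intermediate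
15 | 2-[6,7-bis(benzyloxy)-2-oxo-2H-chromen-3-yl]acetic acid | OC(=O)Cc1cc2cc(OCc3ccccc3)c(OCc3ccccc3)cc2oc1=O | intermediate
16 | 6-formyl-2,3,4-trimethoxyphenyl 2-[6,7-bis(benzyloxy)-2-oxo-2H-chromen-3-yl]acetate | COc1cc(C=O)c(OC(=O)Cc2cc3cc(OCc4ccccc4)c(OCc4ccccc4)cc3oc2=O)c(OC)c1OC | intermediate
17 | 6',7'-bis(benzyloxy)-6,7,8-trimethoxy-3,3'-bicoumarin | COc1cc2cc(-c3cc4cc(OCc5ccccc5)c(OCc5ccccc5)cc4oc3=O)c(=O)oc2c(OC)c1OC | intermediate
18 | 6',7'-dihydroxy-6,7,8-trimethoxy-3,3'-bicoumarin | COc1cc2cc(-c3cc4cc(O)c(O)cc4oc3=O)c(=O)oc2c(OC)c1OC | intermediate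
19 | arteminorin C | COc1cc2cc(-c3cc4cc(O)c(O)cc4oc3=O)c(=O)oc2c(OC)c1O | target

Total step count: 9. Longest linear sequence: 7 (steps 1, 2, 3, 4, 7, 8, 9).

Steps most likely to fail

Step 9. Chloride may also attack the C6 or C8 methyl groups, the cleavage may stall, or the lactones may be damaged by dimethylamine released from hot DMF. The fallback moves the demethylation ahead of the coupling, where the methoxy group to be cleaved is para to a free formyl group, and carries the new phenol through as an acetate. Starting from 10, LiCl in DMF at 150 °C should give 2,4-dihydroxy-3,5-dimethoxybenzaldehyde F1. Condensing it with acid 15 in Ac2O/Et3N closes the pyranone and masks the phenol in the same operation, giving 7-acetoxy-6',7'-bis(benzyloxy)-6,8-dimethoxy-3,3'-bicoumarin F2. Methanolysis of the acetate (HCl, MeOH, reflux) leads to 6',7'-bis(benzyloxy)-7-hydroxy-6,8-dimethoxy-3,3'-bicoumarin F3. Hydrogenolysis over Pd/C then rejoins the route at target 19.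

Step 6. The aldol closure may be slow in the melt, the product may condense a second time with 12 to give the symmetrical bicoumarin, and decarboxylation or loss of benzyl groups may occur at this temperature. The fallback forms C3'=C4' by Wittig olefination instead of aldol condensation. Starting from 12, dimethyl 2-(triphenylphosphoranylidene)succinate in refluxing N,N-diethylaniline should give dimethyl (E)-2-[4,5-bis(benzyloxy)-2-hydroxybenzylidene]succinate F4. Under the same conditions this isomerises and lactonises to methyl 2-[6,7-bis(benzyloxy)-2-oxo-2H-chromen-3-yl]acetate F5. Saponification with LiOH in aqueous THF, followed by acidification to reclose any opened lactone, rejoins the route at acid 15.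

Step 2. Capture of the hindered tertiary alkoxide may be incomplete, the acetal oxygens may be methylated with loss of the acetal, or a second addition to the squarate may occur. The fallback leaves the C6 oxygen free through the ring expansion and methylates it later, when hydrogen bonding distinguishes the two phenols. Starting from 2 and 3, alkoxide 5 is quenched with aqueous NH4Cl to give 4-[(E)-3,3-diethoxyprop-1-enyl]-4-hydroxy-2,3-dimethoxycyclobut-2-en-1-one F6. The same thermal ring expansion in degassed toluene should give 2-(diethoxymethyl)-5,6-dimethoxybenzene-1,4-diol F7. Dilute HCl under argon then unmasks 2,5-dihydroxy-3,4-dimethoxybenzaldehyde F8. One equivalent of MeI with K2CO3 in acetone should methylate only the 5-OH, because the 2-OH is chelated to the aldehyde, and the route is rejoined at 10.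

Further compounds
F1 | step 9 | 2,4-dihydroxy-3,5-dimethoxybenzaldehyde | COc1cc(C=O)c(O)c(OC)c1O
F2 | step 9 | 7-acetoxy-6',7'-bis(benzyloxy)-6,8-dimethoxy-3,3'-bicoumarin | COc1cc2cc(-c3cc4cc(OCc5ccccc5)c(OCc5ccccc5)cc4oc3=O)c(=O)oc2c(OC)c1OC(C)=O
F3 | step 9 | 6',7'-bis(benzyloxy)-7-hydroxy-6,8-dimethoxy-3,3'-bicoumarin | COc1cc2cc(-c3cc4cc(OCc5ccccc5)c(OCc5ccccc5)cc4oc3=O)c(=O)oc2c(OC)c1O
F4 | step 6 | dimethyl (E)-2-[4,5-bis(benzyloxy)-2-hydroxybenzylidene]succinate | COC(=O)C/C(C(=O)OC)=C\c1cc(OCc2ccccc2)c(OCc2ccccc2)cc1O
F5 | step 6 | methyl 2-[6,7-bis(benzyloxy)-2-oxo-2H-chromen-3-yl]acetate | COC(=O)Cc1cc2cc(OCc3ccccc3)c(OCc3ccccc3)cc2oc1=O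
F6 | step 2 | rac-4-[(E)-3,3-diethoxyprop-1-enyl]-4-hydroxy-2,3-dimethoxycyclobut-2-en-1-one | COC1=C(OC)C(O)(/C=C/C(OCC)OCC)C1=O
F7 | step 2 | 2-(diethoxymethyl)-5,6-dimethoxybenzene-1,4-diol | COc1c(O)cc(C(OCC)OCC)c(O)c1OC
F8 | step 2 | 2,5-dihydroxy-3,4-dimethoxybenzaldehyde | COc1c(O)cc(C=O)c(O)c1OC
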